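The ten-membered ring is disconnected at both alkenes of its 1,5-diene C10=C1–C2–C3–C4=C5, like a metathesis read backwards. This gives a cyclobutene (C1–C4) and a cyclohexenone (C5–C10) in which C6, C7 and C8 are already in place. One enone–alkene photocycloaddition bonds C10 to C1 and C5 to C4 and stores the strain of a bicyclo[2.2.0]hexane. Heating then breaks C1–C4 and C5–C10 and releases the macrocycle. The photosubstrate is a cis-fused bicyclic enone lactone with the C14 ester on C10. Shikimic acid supplies C8 directly and C7 by one inversion. This β-acyloxy ketone is one elimination away from a phenol, so it is unveiled only by a final neutral oxidation.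

Key step: step 10

Remark on the chemistry: germacrane numbering is used for all intermediates (ring C1–C10, lactone carbons C11 and C12, methylene C13, C14 on C10, C15 on C4, O6/O7/O8 on C6/C7/C8). The target is 6R,7R,8R with both ring alkenes cis within the ring.

Remark on the chemistry: centres that are not controlled and vanish later are written without descriptor (sulfur in 3 and 5, C11 in 7–9, 24 and 25, the hemiacetal carbon in 20–22).

Step 1
Reactants: 1 (−)-shikimic acid
Product: 2 methyl shikimate
Conditions: MeOH, camphorsulfonic acid (cat.), reflux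
Reagents that add atoms: methanol, CO
Why: Fischer esterification of the only carboxyl group, with no stereocentre involved.

Step 2
Reactants: 2 methyl shikimate
Product: 3 methyl shikimate O6/O7 cyclic sulfite
Conditions: SOCl2 (1.05 equiv), Et3N, CH2Cl2, 0 °C
Reagents that add atoms: thionyl chloride, O=S(Cl)Cl
Why: Cyclic sulfite formation is selective because only the cis-diol O6/O7 can be spanned by a five-membered ring without strain, so O8 remains free and no C–O bond is broken.

Step 3
Reactants: 3 methyl shikimate O6/O7 cyclic sulfite; 4 mono-tert-butyl malonate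
Product: 5 O8 tert-butyl malonate of the cyclic sulfite
Conditions: DCC, DMAP (cat.), CH2Cl2, 0 → 23 °C
Reagents that add atoms: none
Why: Steglich esterification of the single free hydroxyl hangs the future C11–C12 unit on O8, on the ring face opposite to the C7–O bond.

Step 4
Reactants: 5 O8 tert-butyl malonate of the cyclic sulfite
Product: 6 O6/O7 cyclic sulfate
Conditions: RuCl3 (cat.), NaIO4, MeCN/EtOAc/H2O, 0 °C
Reagents that add atoms: sodium periodate, [Na+].[O-]I(=O)(=O)=O
Why: Catalytic RuO4 oxidation of a cyclic sulfite to the cyclic sulfate is a standard diol activation and is fast enough at 0 °C to spare the electron-poor trisubstituted enoate.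

Step 5
Reactants: 6 O6/O7 cyclic sulfate
Product: 8 cis-fused hydroxy lactone tert-butyl ester, via sulfate monoester sodium salt 7 (not isolated)
Conditions: NaH (1.05 equiv), THF, 0 → 23 °C; then H2SO4 (cat.), H2O (2 equiv), THF, 23 °C
Reagents that add atoms: none
Why: Malonate alkylation by a cyclic sulfate, run intramolecularly: the three-atom tether lets the carbanion reach only C7 (5-exo-tet) and only from the face anti to the C7–O bond, so SN2 inversion sets C7 and closes the lactone cis-fused, and dilute acid then cleaves the C6 sulfate monoester at sulfur.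

Step 6
Reactants: 8 cis-fused hydroxy lactone tert-butyl ester
Product: 10 allylic alcohol lactone, via malonic-type acid 9 (not isolated)
Conditions: CF3CO2H, CH2Cl2, 0 → 23 °C; concentrate; toluene, 110 °C
Reagents that add atoms: none
Why: Acidolysis of the tert-butyl ester and thermal decarboxylation of the resulting malonic-type acid remove the activating group without base and erase the uncontrolled C11 centre.

Step 7
Reactants: 10 allylic alcohol lactone
Product: 11 cis-fused enone lactone
Conditions: Dess–Martin periodinane, CH2Cl2, 0 → 23 °C; cold rapid work-up, used at once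
Reagents that add atoms: none
Why: Dess–Martin oxidation of the allylic alcohol runs under neutral to weakly acidic conditions, which is essential because base would turn this β-acyloxy ketone into a phenol by E1cB loss of the C8 carboxylate followed by tautomerisation.

Step 8
Reactants: 12 ethyl 1-bromocyclobutane-1-carboxylate
Product: 13 cyclobut-1-ene-1-carboxylic acid
Conditions: KOH (powder), toluene, reflux; then aq. HCl
Reagents that add atoms: potassium hydroxide, [K+].[OH-]
Why: Ester saponification and E2 dehydrobromination in one operation is the established entry to cyclobutene-1-carboxylic acid.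

Step 9
Reactants: 13 cyclobut-1-ene-1-carboxylic acid
Product: 14 methyl cyclobut-1-ene-1-carboxylate
Conditions: MeI, K2CO3, DMF, 23 °C
Reagents that add atoms: iodomethane, CI
Why: SN2 O-methylation of the carboxylate avoids the acid and heat that polymerise this strained acrylate, which is distilled and used at once.

Step 10
Reactants: 11 cis-fused enone lactone; 14 methyl cyclobut-1-ene-1-carboxylate
Product: 15 cis-anti-cis tricyclic keto lactone diester
Conditions: hν (365 nm LED, or medium-pressure Hg lamp with uranium-glass filter), 14 (5 equiv), degassed CH2Cl2, −20 °C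
Reagents that add atoms: none
Why: Excitation and intersystem crossing give the twisted enone triplet, which bonds from C10 to the unsubstituted alkene carbon C1; the triplet 1,4-biradical (α-keto radical at C5, tertiary ester-stabilised radical at C4) closes C5–C4 after spin inversion, so the one new ring, the central cyclobutane, is closed stepwise by radical recombination in a formal [2+2] mode. The closest known reaction type is the intermolecular enone–alkene [2+2] photocycloaddition, for which cyclohexenones and cyclobutene-1-carboxylates are an established pairing that gives tricyclo[4.4.0.0(2,5)]decanones. The selectivity that matters is head-to-head regiochemistry: the ester on C4 stabilises the radical left by the first bond, whereas the opposite orientation would have to join the two fully substituted carbons C10 and C4, so its biradical should revert to the partners. C10 and C5 are set by approach to the convex face of the cup-shaped cis-bicycle, anti to C11 and O8, and the six–four junction ends cis because a trans-fused cyclobutane on the cyclohexanone is much more strained. C1 and C4 are necessarily cis on the small ring and turn C2–C3 away from C6 and C9, which gives the cis-anti-cis array. All four centres vanish in step 11, so facial or syn/anti leakage is harmless, and long-wavelength light, low temperature and excess alkene hold back enone dimerisation and secondary photolysis.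

Step 11
Reactants: 15 cis-anti-cis tricyclic keto lactone diester
Product: 17 cis,cis-cyclodecadienone lactone diester, via 4Z cyclodecadienone 16 (not isolated)
Conditions: degassed mesitylene (0.01 M), BHT (cat.), silanised flask, 165 °C; cool to 23 °C, I2 (5 mol %), visible light
Reagents that add atoms: none
Why: Thermal cycloreversion of a bicyclo[2.2.0]hexane (C1–C4 breaks to an ester-stabilised 1,4-diyl, then C5–C10 breaks) followed by iodine-atom-catalysed E/Z equilibration: the chair diyl that keeps the C14 ester and C6 equatorial should deliver the 1(10)-cis,4-trans diene 16, and reversible addition of an iodine atom to its strained, maleate-like C4=C5 bond funnels it to the fumarate-like isomer 17, in which both alkenes are cis in the ring and conjugated, a stabilisation that also works against Cope rearrangement to the divinylcyclohexane.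

Step 12
Reactants: 17 cis,cis-cyclodecadienone lactone diester
Product: 18 6S allylic alcohol
Conditions: NaBH4, CeCl3·7H2O, MeOH/CH2Cl2, −78 °C
Reagents that add atoms: none
Why: Luche reduction gives 1,2-addition to the ene-keto-ester, and with the ring bond C7–C8 perpendicular to the carbonyl plane and C11 gauche to the oxygen (the Felkin–Anh arrangement, which here coincides with peripheral attack on the medium ring) hydride should arrive anti to C8 and set C6 as S, with O6 cis to C11, the epimer required for the inversion that follows.

Step 13
Reactants: 18 6S allylic alcohol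
Product: 19 6R 4-nitrobenzoate
Conditions: 4-O2NC6H4CO2H, PPh3, DIAD, toluene, 0 → 23 °C
Reagents that add atoms: 4-nitrobenzoic acid, O=C(O)c1ccc(cc1)[N+](=O)[O-]
Why: Mitsunobu reaction, in which SN2 displacement of the oxyphosphonium group by the acidic nitrobenzoate inverts C6 to the R configuration of the target, SN2' attack being blocked because C4 is fully substituted and electron-poor.

Step 14
Reactants: 19 6R 4-nitrobenzoate
Product: 21 triol 6,12-lactol, via 8,12-lactol 20 (not isolated)
Conditions: iBu2AlH (9 equiv), CH2Cl2, −78 °C; aq. potassium sodium tartrate, 23 °C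
Reagents that add atoms: none
Why: Hydride reduction with iBu2AlH turns both enoates into allylic alcohols without touching alkene geometry, cleaves the nitrobenzoate and halts at the lactol aluminate, so C14 is reduced while O8 is still masked and cannot lactonise onto it, and on work-up the hemiacetal opens and recloses freely and should settle on O6, because a trans-fused five-membered ring leaves the C5–C6–C7–C8 torsion near 150° whereas a cis-fused one forces C6–C7–C8–C9 to about 35° in the ten-membered ring.

Step 15
Reactants: 21 triol 6,12-lactol
Product: 22 bis-TBS 6,12-lactol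
Conditions: TBSCl (2.1 equiv), imidazole, CH2Cl2, 0 °C
Reagents that add atoms: tert-butyldimethylsilyl chloride, CC(C)(C)[Si](C)(C)Cl
Why: Selective silylation, since the two primary allylic hydroxyls react far faster with TBSCl than the hindered secondary C8 hydroxyl or the hemiacetal hydroxyl.

Step 16
Reactants: 22 bis-TBS 6,12-lactol
Product: 23 trans-fused 6,12-lactone with free C8 hydroxyl
Conditions: Ag2CO3 on Celite, toluene, 80 °C
Reagents that add atoms: none
Why: Fétizon oxidation, in which Ag2CO3 on Celite oxidises hemiacetals much faster than isolated secondary alcohols, so the lactol becomes the lactone on O6 while the C8 hydroxyl survives.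

Step 17
Reactants: 23 trans-fused 6,12-lactone with free C8 hydroxyl
Product: 26 methylene lactone alcohol, via Mannich base 24 (not isolated), via methiodide 25 (not isolated)
Conditions: LiN(iPr)2 (3 equiv), THF, −78 °C; Me2N=CH2 I, −78 → 0 °C; aq. work-up; MeI, MeOH, 23 °C; aq. NaHCO3, CH2Cl2
Reagents that add atoms: Eschenmoser's salt, C[N+](C)=C.[I-]; iodomethane, CI (its methyl group enters 25 only and leaves again with the amine)
Why: Eschenmoser methylenation, in which the alkoxide–enolate dianion undergoes a Mannich reaction at C11 and Hofmann-type elimination of the quaternised amine gives the exocyclic methylene, so the transient C11 centre is irrelevant.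

Step 18
Reactants: 26 methylene lactone alcohol; 27 isovaleric anhydride
Product: 28 C8 isovalerate bis-TBS ether
Conditions: DMAP, Et3N, CH2Cl2, 0 → 23 °C
Reagents that add atoms: none
Why: DMAP-catalysed acyl transfer to the only free hydroxyl installs the isovalerate with retention at C8, and placing it after step 17 keeps a second enolisable ester out of the methylenation.

Step 19
Reactants: 28 C8 isovalerate bis-TBS ether
Product: 29 target CNP0199826.1
Conditions: HF·pyridine, pyridine, THF, 0 → 23 °C
Reagents that add atoms: none
Why: Fluoride-mediated desilylation under buffered, weakly acidic conditions frees both primary allylic alcohols without Michael addition to the methylene lactone or acyl migration.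

Compound list
1 | (−)-shikimic acid, (3R,4S,5R)-3,4,5-trihydroxycyclohex-1-ene-1-carboxylic acid | O[C@@H]1C=C(C(=O)O)C[C@@H](O)[C@@H]1O | starting material
2 | methyl shikimate | O[C@@H]1C=C(C(=O)OC)C[C@@H](O)[C@@H]1O | intermediate
3 | methyl shikimate O6/O7 (3,4-O) cyclic sulfite, O8 hydroxyl free | COC(=O)C1=C[C@H]2OS(=O)O[C@H]2[C@H](O)C1 | intermediate
4 | mono-tert-butyl malonate (3-tert-butoxy-3-oxopropanoic acid) | CC(C)(C)OC(=O)CC(=O)O | starting material
5 | cyclic sulfite carrying the tert-butyl malonate on O8 | COC(=O)C1=C[C@H]2OS(=O)O[C@H]2[C@H](OC(=O)CC(=O)OC(C)(C)C)C1 | intermediate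
6 | corresponding O6/O7 cyclic sulfate | COC(=O)C1=C[C@H]2OS(=O)(=O)O[C@H]2[C@H](OC(=O)CC(=O)OC(C)(C)C)C1 | intermediate
7 | sodium salt of the C6 sulfate monoester of the cis-fused lactone (CO2tBu on C11) | COC(=O)C1=C[C@@H](OS(=O)(=O)[O-])[C@@H]2C(C(=O)OC(C)(C)C)C(=O)O[C@@H]2C1.[Na+] | intermediate
8 | cis-fused lactone with C6 hydroxyl, CO2tBu on C11 and the C5=C10 enoate | COC(=O)C1=C[C@@H](O)[C@@H]2C(C(=O)OC(C)(C)C)C(=O)O[C@@H]2C1 | intermediate
9 | corresponding C11 carboxylic acid | COC(=O)C1=C[C@@H](O)[C@@H]2C(C(=O)O)C(=O)O[C@@H]2C1 | intermediate
10 | methyl (3aS,4R,7aR)-4-hydroxy-2-oxo-2,3,3a,4,7,7a-hexahydrobenzofuran-6-carboxylate | COC(=O)C1=C[C@@H](O)[C@@H]2CC(=O)O[C@@H]2C1 | intermediate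
11 | methyl (3aR,7aR)-2,4-dioxo-2,3,3a,4,7,7a-hexahydrobenzofuran-6-carboxylate, cis-fused enone lactone | O=C1C=C(C(=O)OC)C[C@H]2OC(=O)C[C@@H]12 | intermediate
12 | ethyl 1-bromocyclobutane-1-carboxylate | CCOC(=O)C1(Br)CCC1 | starting material
13 | cyclobut-1-ene-1-carboxylic acid | OC(=O)C1=CCC1 | intermediate
14 | methyl cyclobut-1-ene-1-carboxylate | COC(=O)C1=CCC1 | intermediate
15 | head-to-head photoadduct: cis-anti-cis tricyclo[4.4.0.0(2,5)]decanone with cis-fused 8,12-lactone, esters on C10 and C4, cyclobutane anti to the lactone | O=C1[C@H]2[C@@](C(=O)OC)(C[C@H]3OC(=O)C[C@@H]13)[C@@H]4CC[C@]24C(=O)OC | intermediate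
16 | cyclodeca-1(10),4-dien-6-one 8,12-lactone diester, C1=C10 cis in ring, C4=C5 trans in ring (4Z) | O=C1/C=C(\C(=O)OC)CC/C=C(/C(=O)OC)C[C@H]2OC(=O)C[C@@H]12 | intermediate
17 | same skeleton with both alkenes cis in ring (1(10)E,4E enoates) | O=C1/C=C(/C(=O)OC)CC/C=C(/C(=O)OC)C[C@H]2OC(=O)C[C@@H]12 | intermediate
18 | 6S allylic alcohol (O6 cis to C11), 8,12-lactone, dimethyl ester | O[C@H]1/C=C(/C(=O)OC)CC/C=C(/C(=O)OC)C[C@H]2OC(=O)C[C@@H]12 | intermediate
19 | 6R 4-nitrobenzoate (O6 trans to C11), 8,12-lactone, dimethyl ester | O=C(O[C@@H]1/C=C(/C(=O)OC)CC/C=C(/C(=O)OC)C[C@H]2OC(=O)C[C@@H]12)c1ccc(cc1)[N+](=O)[O-] | intermediate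
20 | 8,12-lactol with free 6R hydroxyl and C14, C15 hydroxymethyl groups | O[C@@H]1/C=C(/CO)CC/C=C(/CO)C[C@H]2OC(O)C[C@@H]12 | intermediate
21 | trans-fused 6,12-lactol with free C8, C14 and C15 hydroxyls | C1C(O)O[C@@H]2/C=C(/CO)CC/C=C(/CO)C[C@@H](O)[C@@H]12 | intermediate
22 | 14,15-bis-TBS ether of 21 | C1C(O)O[C@@H]2/C=C(/CO[Si](C)(C)C(C)(C)C)CC/C=C(/CO[Si](C)(C)C(C)(C)C)C[C@@H](O)[C@@H]12 | intermediate
23 | trans-fused 6,12-lactone, free C8 hydroxyl, 14,15-bis-TBS ether | C1C(=O)O[C@@H]2/C=C(/CO[Si](C)(C)C(C)(C)C)CC/C=C(/CO[Si](C)(C)C(C)(C)C)C[C@@H](O)[C@@H]12 | intermediate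
24 | C11 dimethylaminomethyl lactone (Mannich base) | CN(C)CC1C(=O)O[C@@H]2/C=C(/CO[Si](C)(C)C(C)(C)C)CC/C=C(/CO[Si](C)(C)C(C)(C)C)C[C@@H](O)[C@@H]12 | intermediate
25 | corresponding trimethylammonium iodide | C[N+](C)(C)CC1C(=O)O[C@@H]2/C=C(/CO[Si](C)(C)C(C)(C)C)CC/C=C(/CO[Si](C)(C)C(C)(C)C)C[C@@H](O)[C@@H]12.[I-] | intermediate
26 | α-methylene 6,12-lactone, free C8 hydroxyl, 14,15-bis-TBS ether | C=C1C(=O)O[C@@H]2/C=C(/CO[Si](C)(C)C(C)(C)C)CC/C=C(/CO[Si](C)(C)C(C)(C)C)C[C@@H](O)[C@@H]12 | intermediate
27 | isovaleric anhydride (3-methylbutanoic anhydride) | CC(C)CC(=O)OC(=O)CC(C)C | starting material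
28 | C8 isovalerate of 26 | C=C1C(=O)O[C@@H]2/C=C(/CO[Si](C)(C)C(C)(C)C)CC/C=C(/CO[Si](C)(C)C(C)(C)C)C[C@@H](OC(=O)CC(C)C)[C@@H]12 | intermediate
29 | CNP0199826.1, (6R,7R,8R)-8-isovaleryloxy-14,15-dihydroxygermacra-1(10),4,11(13)-trien-6,12-olide with both ring alkenes cis in ring | C=C1C(=O)O[C@@H]2/C=C(/CO)CC/C=C(/CO)C[C@@H](OC(=O)CC(C)C)[C@@H]12 | target

Total step count: 19. Longest linear sequence: 17 (steps 1–7 and 10–19).

Steps most likely to fail

**Step 10.**
- What may go wrong: initial bonding at the less hindered C5 could leak material into the head-to-tail orientation. The strained acrylate could also oligomerise, or the fragile enone could decay slowly, before the two partners meet.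
- Fallback: build the bicyclo[2.2.0]hexane in two photochemical stages instead of bringing in a preformed cyclobutene.
- Setting out from 11, irradiation with methyl propiolate (enone–alkyne [2+2] photocycloaddition) forms the same two bonds, C10–C1 and C5–C4. The terminal alkyne carbon goes to the hindered C10, and the product is the cyclobutene adduct F1.
- A sensitised [2+2] addition of ethylene to the cyclobutene-carboxylate bond C1=C4, from its convex face, then adds C2 and C3. The route is rejoined at 15.

**Step 11.**
- What may go wrong: at the temperature needed for cycloreversion the hot cyclodecadienone may drift into the divinylcyclohexane by Cope rearrangement. The β-acyloxy ketone may also lose the C8 carboxylate.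
- Fallback: remove the ketone before heating, which is the variant closest to the known alcohol-level thermolyses.
- Setting out from 15, NaBH4/CeCl3 reduction from the face anti to the cyclobutane gives the tricyclic 6R alcohol F2.
- F2 is silylated at once (TBSOTf, 2,6-lutidine) to the silyl ether F3, so that O6 cannot lactonise onto the C15 ester.
- Thermolysis gives the 4Z cyclodecadiene silyl ether F4, which iodine and light equilibrate in the same flask to the cis,cis silyl ether F5.
- HF·pyridine frees the 6R allylic alcohol F6, which goes directly into the iBu2AlH reduction of step 14 and rejoins the route at 21. Steps 12 and 13 drop out.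

**Step 17.**
- What may go wrong: dianion formation may be incomplete, aminomethylation may occur on oxygen, or the C8 alkoxide may pull the lactone back to O8. Any of these could stall the Mannich step.
- Fallback: methylenate at the aldehyde oxidation level without strong base.
- Setting out from 22, Me2N=CH2 I and Et3N in CH2Cl2 methylenate the open hydroxy aldehyde form and give the α-methylene lactol F7.
- MnO2 then oxidises this allylic hemiacetal to the methylene lactone. The route is rejoined at 26, bypassing 23.

Further compounds
F1 | step 10 | cyclobutene photoadduct of 11 and methyl propiolate (C1=C4 alkene, C15 ester on C4) | O=C1[C@H]2[C@@](C(=O)OC)(C[C@H]3OC(=O)C[C@@H]13)C=C2C(=O)OC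
F2 | step 11 | tricyclic 6R alcohol (O6 cis to the cyclobutane, trans to C11) | O[C@@H]1[C@H]2[C@@](C(=O)OC)(C[C@H]3OC(=O)C[C@@H]13)[C@@H]4CC[C@]24C(=O)OC
F3 | step 11 | TBS ether of F2 | CC(C)(C)[Si](C)(C)O[C@@H]1[C@H]2[C@@](C(=O)OC)(C[C@H]3OC(=O)C[C@@H]13)[C@@H]4CC[C@]24C(=O)OC
F4 | step 11 | 4Z cyclodecadiene 6-O-TBS ether, 8,12-lactone, dimethyl ester | CC(C)(C)[Si](C)(C)O[C@@H]1/C=C(\C(=O)OC)CC/C=C(/C(=O)OC)C[C@H]2OC(=O)C[C@@H]12
F5 | step 11 | cis,cis cyclodecadiene 6-O-TBS ether, 8,12-lactone, dimethyl ester | CC(C)(C)[Si](C)(C)O[C@@H]1/C=C(/C(=O)OC)CC/C=C(/C(=O)OC)C[C@H]2OC(=O)C[C@@H]12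
F6 | step 11 | 6R allylic alcohol, C6 epimer of 18 | O[C@@H]1/C=C(/C(=O)OC)CC/C=C(/C(=O)OC)C[C@H]2OC(=O)C[C@@H]12
F7 | step 17 | α-methylene 6,12-lactol, free C8 hydroxyl, 14,15-bis-TBS ether | C=C1C(O)O[C@@H]2/C=C(/CO[Si](C)(C)C(C)(C)C)CC/C=C(/CO[Si](C)(C)C(C)(C)C)C[C@@H](O)[C@@H]12
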